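**Plan**

1. Retrosynthetic cuts, in order: C2–C3 (undone as a 1,2-shift, giving a ring-contracted 3-formyl-2,3-dihydrobenzofuran-3-ol in which C2 is bonded to the future C4); that temporary C2–C4 bond; then O1–C2 (benzyl ether), C4–C4a (aryl–oxalyl) and C6–C1'' (aryl–geranyl).
2. Enabling feature: C2 is a benzylic ether carbon (on O1 and ring B) whose hydrogen lies delta to the C4 carbonyl oxygen (O=C4–C4a–C8a–O1–C2–H), and the C3 carbinol sits next to C4, so it can be drawn from a carboxyl carbon on the ketone.
3. Forward: ring A is dressed first on 5-methoxyresorcinol by three directed ortho-lithiations (silyl block at the future C8, geranyl at C6, menthyl oxalyl at C4a). Geranyl enters by SN2 allylation, because a sigmatropic delivery through an aryl geranyl ether would scramble the 2,3-alkene.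
4. Ring B is then attached as its benzyl ether, the five-membered O1–C2–C4 ring is closed by light, and ring C arises from it by alpha-ketol ring expansion; acid removes the two acetals last.
5. Stereochemistry: C2 is created in the photocyclisation and secured by separating menthyl-ester diastereomers, then migrates with retention; C3 is created trans in the 1,2-shift; the E alkene is carried unchanged from geranyl bromide.

Key step: step 10

Assumption: in benzene the biradical is taken to close with the new aryl group cis to the hydroxyl (trans to the ester), so that essentially the (2R,3R) and (2S,3S) menthyl esters arise and only this pair needs separating.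

**Route**

Step 1
Reactants: 1 5-methoxyresorcinol
Product: 2 1-methoxy-3,5-bis(methoxymethoxy)benzene
Conditions: NaH, MOMCl, DMF, 0 °C → rt
Reagents that add atoms: chloromethyl methyl ether, COCCl
Why: Double Williamson-type O-alkylation of the phenoxides gives the bis-acetal, whose MOM groups serve later as ortho-directing groups and as protection for the future C7–OH and O1.

Step 2
Reactants: 2 1-methoxy-3,5-bis(methoxymethoxy)benzene
Product: 4 [4-methoxy-2,6-bis(methoxymethoxy)phenyl]trimethylsilane, via aryllithium 3 (not isolated)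
Conditions: n-BuLi, THF, 0 °C; TMSCl, −78 °C → rt
Reagents that add atoms: chlorotrimethylsilane, C[Si](C)(C)Cl
Why: Directed ortho-metalation should be fastest at the hydrogen flanked by the two chelating MOM ethers, and silylation of that carbon (the future C8) blocks it so that every later lithiation must occur beside the methoxy group.

Step 3
Reactants: 4 [4-methoxy-2,6-bis(methoxymethoxy)phenyl]trimethylsilane; 5 geranyl bromide, (2E)-1-bromo-3,7-dimethylocta-2,6-diene
Product: 7 {3-[(2E)-3,7-dimethylocta-2,6-dien-1-yl]-4-methoxy-2,6-bis(methoxymethoxy)phenyl}trimethylsilane, via aryllithium 6 (not isolated)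
Conditions: n-BuLi, TMEDA, THF, 0 °C; CuBr·SMe2 (10 mol %), 5, −78 → 0 °C
Reagents that add atoms: none
Why: The second directed ortho-metalation can only occur at one of the two equivalent positions between OMe and OMOM, and copper-catalysed SN2 allylation of the aryl anion forms the aryl–C1'' bond without touching the E-configured 2,3-alkene.

Step 4
Reactants: 8 (−)-menthol, (1R,2S,5R)-2-isopropyl-5-methylcyclohexan-1-ol
Product: 9 (1R,2S,5R)-menthyl chlorooxoacetate
Conditions: (COCl)2 (excess), CH2Cl2, 0 °C → rt; evaporation
Reagents that add atoms: oxalyl chloride, ClC(=O)C(=O)Cl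
Why: Acylation of the secondary alcohol by excess oxalyl chloride stops at the half-ester acid chloride, which is used crude.

Step 5
Reactants: 7 the geranylated silane; 9 (1R,2S,5R)-menthyl chlorooxoacetate
Product: 11 (1R,2S,5R)-menthyl 2-{3-geranyl-2-methoxy-4,6-bis(methoxymethoxy)-5-(trimethylsilyl)phenyl}-2-oxoacetate, via aryllithium 10 (not isolated)
Conditions: n-BuLi, TMEDA, THF, 0 °C; cannulation into 9 (1.5 equiv), THF, −78 °C
Reagents that add atoms: none
Why: The last ring hydrogen, between OMe and OMOM, is removed by directed ortho-metalation (the silyl neighbour turns the MOM group towards it), and inverse addition of the hindered aryllithium to the acid chloride gives the aryl alpha-keto ester by nucleophilic acyl substitution without over-addition.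

Step 6
Reactants: 11 the silylated keto ester
Product: 12 (1R,2S,5R)-menthyl 2-[3-geranyl-6-hydroxy-2-methoxy-4-(methoxymethoxy)phenyl]-2-oxoacetate
Conditions: 2 M aq. HCl, MeOH–THF, 0 °C → rt, stopped at the monophenol
Reagents that add atoms: none
Why: Acid-catalysed acetal methanolysis is fastest for the MOM ether ortho to the ketone (carbonyl-assisted, hydrogen-bonded phenol product), and under the same protic conditions the electron-rich aryl silane should undergo ipso-protodesilylation, restoring hydrogen at the future C8.

Step 7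
Reactants: 13 4-hydroxybenzyl alcohol
Product: 14 [4-(methoxymethoxy)phenyl]methanol
Conditions: MOMCl, K2CO3, acetone, 0 °C → rt
Reagents that add atoms: chloromethyl methyl ether, COCCl
Why: Chemoselective Williamson O-alkylation, since carbonate deprotonates only the phenol and leaves the benzylic alcohol free.

Step 8
Reactants: 14 [4-(methoxymethoxy)phenyl]methanol
Product: 15 1-(chloromethyl)-4-(methoxymethoxy)benzene
Conditions: PPh3, NCS, THF, 0 °C → rt; used at once
Reagents that add atoms: N-chlorosuccinimide, O=C1CCC(=O)N1Cl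
Why: Appel-type chlorination through an alkoxyphosphonium salt converts the benzylic alcohol into the chloride under neutral conditions that spare the acetal.

Step 9
Reactants: 12 the hydroxy keto ester; 15 1-(chloromethyl)-4-(methoxymethoxy)benzene
Product: 16 (1R,2S,5R)-menthyl 2-{3-geranyl-2-methoxy-4-(methoxymethoxy)-6-{[4-(methoxymethoxy)phenyl]methoxy}phenyl}-2-oxoacetate
Conditions: K2CO3, Bu4NI (cat.), DMF, rt → 40 °C
Reagents that add atoms: none
Why: Williamson etherification of the chelated ortho-hydroxy keto ester with the reactive 4-alkoxybenzyl chloride forms the O1–C2 bond and places the benzylic hydrogens delta to the ketone oxygen.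

Step 10
Reactants: 16 the ortho-(4-alkoxybenzyloxy)aryl glyoxylate
Product: 17 (1R,2S,5R)-menthyl (2R,3R)-5-geranyl-3-hydroxy-4-methoxy-6-(methoxymethoxy)-2-[4-(methoxymethoxy)phenyl]-2,3-dihydro-1-benzofuran-3-carboxylate (hydroxyl cis to the 2-aryl group)
Conditions: hν (365 nm, Pyrex), degassed benzene (5 mM), 20 °C; then SiO2 chromatography and crystallisation to isolate the (2R,3R) diastereomer
Reagents that add atoms: none
Why: Excitation of the twisted aryl alpha-keto ester (n,π*) gives a triplet whose ketone oxygen abstracts the benzylic ether hydrogen on the future C2 through a six-membered transition state, and the resulting 1,5-biradical (ketyl carbon and alpha-aryloxybenzyl carbon) combines after intersystem crossing to form the new C–C bond. This is a Norrish–Yang photocyclisation, the closest known case being the conversion of ortho-benzyloxyphenyl glyoxylates and ketones into 3-hydroxy-2-aryl-2,3-dihydrobenzofurans. The only ring formed is the five-membered O1–C2–C3–C3a–C7a ring, closed by 1,5-biradical recombination. The relative configuration (aryl cis to hydroxyl, trans to the bulky ester) follows from steric preference in the closing biradical in a non-hydrogen-bonding solvent; the menthyl group is expected to give only a modest facial bias, so the absolute configuration at C2 is secured by separating the (2R,3R) ester from its (2S,3S) diastereomer, with assignment by X-ray analysis. The step needs site selectivity between the two delta C–H positions (OCH2Ar against OCH3) and against hydrogen abstraction from the menthyl carbinol C–H or quenching by the geranyl alkenes; the doubly activated benzylic alpha-oxy C–H bond is much the weakest, and long-wavelength irradiation at high dilution excites only the keto ester.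

Step 11
Reactants: 17 the (2R,3R) benzofuranol ester
Product: 18 (2R,3S)-5-geranyl-3-(hydroxymethyl)-4-methoxy-6-(methoxymethoxy)-2-[4-(methoxymethoxy)phenyl]-2,3-dihydro-1-benzofuran-3-ol
Conditions: LiAlH4, THF, 0 °C; aq. KNaC4H4O6 work-up
Reagents that add atoms: none
Why: Hydride reduction of the hindered ester (after deprotonation of the tertiary hydroxyl) gives the primary alcohol and releases menthol for recovery; no stereocentre is touched and only the C3 descriptor changes.

Step 12
Reactants: 18 the primary–tertiary diol
Product: 19 (2R,3R)-5-geranyl-3-hydroxy-4-methoxy-6-(methoxymethoxy)-2-[4-(methoxymethoxy)phenyl]-2,3-dihydro-1-benzofuran-3-carbaldehyde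
Conditions: (COCl)2, DMSO, CH2Cl2, −78 °C; Et3N, −78 → −20 °C; cold buffered work-up, used crude
Reagents that add atoms: none
Why: Swern oxidation converts the primary alcohol into the aldehyde, while the tertiary alcohol cannot be oxidised and activated DMSO does not cleave the glycol.

Step 13
Reactants: 19 the tertiary alpha-hydroxy aldehyde
Product: 20 (2R,3R)-6-geranyl-3-hydroxy-5-methoxy-7-(methoxymethoxy)-2-[4-(methoxymethoxy)phenyl]-2,3-dihydro-4H-chromen-4-one (2,3-trans)
Conditions: K2CO3 (0.2 equiv), degassed MeOH–THF, 0 °C → rt; AcOH quench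
Reagents that add atoms: none
Why: Alpha-ketol (acyloin) rearrangement with ring expansion: in the alkoxide C2 shifts suprafacially, with retention, from the carbinol carbon to the aldehyde carbon, driven by relief of five-ring strain and formation of the vinylogous-ester aryl ketone, and with the two oxygens anti (protic medium, no chelating metal) the new C3–OH is delivered trans to the C2 aryl group, which is also the more stable diequatorial epimer.

Step 14
Reactants: 20 the bis-MOM trans-dihydroflavonol
Product: 21 (2R,3R)-6-geranyl-3,7-dihydroxy-2-(4-hydroxyphenyl)-5-methoxy-2,3-dihydro-4H-chromen-4-one (target, CNP0177937.1)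
Conditions: 3 M aq. HCl, MeOH, 40 °C
Reagents that add atoms: none
Why: Acid-catalysed methanolysis of the two MOM acetals frees the C7 and C4' phenols under conditions routinely tolerated by prenylated trans-dihydroflavonols, leaving C2, C3 and the geranyl chain untouched.

**Compound list**

1 | 5-methoxyresorcinol | COc1cc(O)cc(O)c1 | starting material
2 | 1-methoxy-3,5-bis(methoxymethoxy)benzene | COCOc1cc(OC)cc(OCOC)c1 | intermediate
3 | [4-methoxy-2,6-bis(methoxymethoxy)phenyl]lithium | [Li]c1c(OCOC)cc(OC)cc1OCOC | intermediate
4 | [4-methoxy-2,6-bis(methoxymethoxy)phenyl]trimethylsilane | C[Si](C)(C)c1c(OCOC)cc(OC)cc1OCOC | intermediate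
5 | geranyl bromide, (2E)-1-bromo-3,7-dimethylocta-2,6-diene | BrC/C=C(\C)CCC=C(C)C | starting material
6 | [2-methoxy-4,6-bis(methoxymethoxy)-5-(trimethylsilyl)phenyl]lithium | C[Si](C)(C)c1c(OCOC)c([Li])c(OC)cc1OCOC | intermediate
7 | {3-[(2E)-3,7-dimethylocta-2,6-dien-1-yl]-4-methoxy-2,6-bis(methoxymethoxy)phenyl}trimethylsilane | C[Si](C)(C)c1c(OCOC)c(C/C=C(\C)CCC=C(C)C)c(OC)cc1OCOC | intermediate
8 | (−)-menthol, (1R,2S,5R)-2-isopropyl-5-methylcyclohexan-1-ol | O[C@@H]1C[C@H](C)CC[C@H]1C(C)C | starting material
9 | (1R,2S,5R)-menthyl chlorooxoacetate | ClC(=O)C(=O)O[C@@H]1C[C@H](C)CC[C@H]1C(C)C | intermediate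
10 | [3-geranyl-2-methoxy-4,6-bis(methoxymethoxy)-5-(trimethylsilyl)phenyl]lithium | C[Si](C)(C)c1c(OCOC)c(C/C=C(\C)CCC=C(C)C)c(OC)c([Li])c1OCOC | intermediate
11 | (1R,2S,5R)-menthyl 2-{3-geranyl-2-methoxy-4,6-bis(methoxymethoxy)-5-(trimethylsilyl)phenyl}-2-oxoacetate | COc1c(C/C=C(\C)CCC=C(C)C)c(OCOC)c([Si](C)(C)C)c(OCOC)c1C(=O)C(=O)O[C@@H]1C[C@H](C)CC[C@H]1C(C)C | intermediate
12 | (1R,2S,5R)-menthyl 2-[3-geranyl-6-hydroxy-2-methoxy-4-(methoxymethoxy)phenyl]-2-oxoacetate | COc1c(C/C=C(\C)CCC=C(C)C)c(OCOC)cc(O)c1C(=O)C(=O)O[C@@H]1C[C@H](C)CC[C@H]1C(C)C | intermediate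
13 | 4-hydroxybenzyl alcohol | OCc1ccc(O)cc1 | starting material
14 | [4-(methoxymethoxy)phenyl]methanol | COCOc1ccc(CO)cc1 | intermediate
15 | 1-(chloromethyl)-4-(methoxymethoxy)benzene | COCOc1ccc(CCl)cc1 | intermediate
16 | (1R,2S,5R)-menthyl 2-{3-geranyl-2-methoxy-4-(methoxymethoxy)-6-{[4-(methoxymethoxy)phenyl]methoxy}phenyl}-2-oxoacetate | COc1c(C/C=C(\C)CCC=C(C)C)c(OCOC)cc(OCc2ccc(OCOC)cc2)c1C(=O)C(=O)O[C@@H]1C[C@H](C)CC[C@H]1C(C)C | intermediate
17 | (1R,2S,5R)-menthyl (2R,3R)-5-geranyl-3-hydroxy-4-methoxy-6-(methoxymethoxy)-2-[4-(methoxymethoxy)phenyl]-2,3-dihydro-1-benzofuran-3-carboxylate | COc1c(C/C=C(\C)CCC=C(C)C)c(OCOC)cc2c1[C@](O)(C(=O)O[C@@H]1C[C@H](C)CC[C@H]1C(C)C)[C@@H](c1ccc(OCOC)cc1)O2 | intermediate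
18 | (2R,3S)-5-geranyl-3-(hydroxymethyl)-4-methoxy-6-(methoxymethoxy)-2-[4-(methoxymethoxy)phenyl]-2,3-dihydro-1-benzofuran-3-ol | COc1c(C/C=C(\C)CCC=C(C)C)c(OCOC)cc2c1[C@](O)(CO)[C@@H](c1ccc(OCOC)cc1)O2 | intermediate
19 | (2R,3R)-5-geranyl-3-hydroxy-4-methoxy-6-(methoxymethoxy)-2-[4-(methoxymethoxy)phenyl]-2,3-dihydro-1-benzofuran-3-carbaldehyde | COc1c(C/C=C(\C)CCC=C(C)C)c(OCOC)cc2c1[C@](O)(C=O)[C@@H](c1ccc(OCOC)cc1)O2 | intermediate
20 | (2R,3R)-6-geranyl-3-hydroxy-5-methoxy-7-(methoxymethoxy)-2-[4-(methoxymethoxy)phenyl]-2,3-dihydro-4H-chromen-4-one | COc1c(C/C=C(\C)CCC=C(C)C)c(OCOC)cc2c1C(=O)[C@H](O)[C@@H](c1ccc(OCOC)cc1)O2 | intermediate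
21 | (2R,3R)-6-geranyl-3,7-dihydroxy-2-(4-hydroxyphenyl)-5-methoxy-2,3-dihydro-4H-chromen-4-one | COc1c(C/C=C(\C)CCC=C(C)C)c(O)cc2c1C(=O)[C@H](O)[C@@H](c1ccc(O)cc1)O2 | target

**Step count**

Total: 14 steps. Longest linear sequence: 11 steps (1, 2, 3, 5, 6, 9, 10, 11, 12, 13, 14).

**Steps most likely to fail**

Step 10. The excited keto ester may decay without hydrogen transfer (quenching by the geranyl alkenes, fragmentation through the menthyl carbinol hydrogen), and the menthyl group may give too little facial bias or diastereomers that do not separate. The fallback gives up the photochemical bond formation and makes ring C by epoxide opening. It sets out from silane 7: lithiation as in step 5 and quenching of aryllithium 10 with N-methoxy-N-methylacetamide should give the methyl ketone 1-{3-geranyl-2-methoxy-4,6-bis(methoxymethoxy)-5-(trimethylsilyl)phenyl}ethan-1-one F1. Alcohol 14 is oxidised with MnO2 to 4-(methoxymethoxy)benzaldehyde F2, and Claisen–Schmidt condensation of the two (KOH, EtOH) should give the (E)-chalcone F3. Nucleophilic asymmetric epoxidation of the enone (poly-L-leucine, urea–H2O2, DBU, THF; Juliá–Colonna conditions), which leaves the electron-rich geranyl alkenes alone, should give the (αR,βS)-epoxide F4. HCl in MeOH then removes the three acetals and the silyl group, and the freed ortho-phenol opens the epoxide at the benzylic carbon with inversion, which rejoins the route at target 21.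

Step 13. The electron-rich aryl carbon may migrate in place of C2, the shift may pass through the chelated geometry and give the 2,3-cis ketol, and under base the product enolate may open ring C (loss of the C2 configuration) or be oxidised by air. The fallback avoids base and separates the shift from the setting of C3. It sets out from aldehyde 19: Al(OtBu)3 in toluene at 60–80 °C should bring about the chelate-controlled shift (oxygens syn) to the cis ketol (2R,3S)-6-geranyl-3-hydroxy-5-methoxy-7-(methoxymethoxy)-2-[4-(methoxymethoxy)phenyl]-2,3-dihydro-4H-chromen-4-one F5. Mitsunobu inversion at C3 with formic acid (PPh3, DIAD, THF) should then give the trans formate (2R,3R)-6-geranyl-5-methoxy-7-(methoxymethoxy)-2-[4-(methoxymethoxy)phenyl]-4-oxo-3,4-dihydro-2H-chromen-3-yl formate F6. The conditions of step 14 cleave the formate together with the acetals, so the sequence rejoins the route at target 21.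

Step 6. Acetal cleavage may not stop at the ortho MOM group (loss of the para MOM as well), or protodesilylation may lag behind. The fallback replaces selective cleavage by full cleavage and selective re-protection. It sets out from keto ester 11: longer treatment with HCl in MeOH at 40 °C removes both acetals and the silyl group to give the diphenol (1R,2S,5R)-menthyl 2-(3-geranyl-4,6-dihydroxy-2-methoxyphenyl)-2-oxoacetate F7. MOMCl (1.05 equiv) with iPr2NEt in CH2Cl2 at 0 °C should then alkylate only the non-chelated hydroxyl para to the ketone, which rejoins the route at phenol 12.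

**Further compounds**

F1 | step 10 | 1-{3-geranyl-2-methoxy-4,6-bis(methoxymethoxy)-5-(trimethylsilyl)phenyl}ethan-1-one | COc1c(C/C=C(\C)CCC=C(C)C)c(OCOC)c([Si](C)(C)C)c(OCOC)c1C(C)=O
F2 | step 10 | 4-(methoxymethoxy)benzaldehyde | COCOc1ccc(C=O)cc1
F3 | step 10 | (2E)-1-{3-geranyl-2-methoxy-4,6-bis(methoxymethoxy)-5-(trimethylsilyl)phenyl}-3-[4-(methoxymethoxy)phenyl]prop-2-en-1-one | COc1c(C/C=C(\C)CCC=C(C)C)c(OCOC)c([Si](C)(C)C)c(OCOC)c1C(=O)/C=C/c1ccc(OCOC)cc1
F4 | step 10 | {3-geranyl-2-methoxy-4,6-bis(methoxymethoxy)-5-(trimethylsilyl)phenyl}{(2R,3S)-3-[4-(methoxymethoxy)phenyl]oxiran-2-yl}methanone | COc1c(C/C=C(\C)CCC=C(C)C)c(OCOC)c([Si](C)(C)C)c(OCOC)c1C(=O)[C@@H]1O[C@H]1c1ccc(OCOC)cc1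
F5 | step 13 | (2R,3S)-6-geranyl-3-hydroxy-5-methoxy-7-(methoxymethoxy)-2-[4-(methoxymethoxy)phenyl]-2,3-dihydro-4H-chromen-4-one | COc1c(C/C=C(\C)CCC=C(C)C)c(OCOC)cc2c1C(=O)[C@@H](O)[C@@H](c1ccc(OCOC)cc1)O2
F6 | step 13 | (2R,3R)-6-geranyl-5-methoxy-7-(methoxymethoxy)-2-[4-(methoxymethoxy)phenyl]-4-oxo-3,4-dihydro-2H-chromen-3-yl formate | COc1c(C/C=C(\C)CCC=C(C)C)c(OCOC)cc2c1C(=O)[C@H](OC=O)[C@@H](c1ccc(OCOC)cc1)O2
F7 | step 6 | (1R,2S,5R)-menthyl 2-(3-geranyl-4,6-dihydroxy-2-methoxyphenyl)-2-oxoacetate | COc1c(C/C=C(\C)CCC=C(C)C)c(O)cc(O)c1C(=O)C(=O)O[C@@H]1C[C@H](C)CC[C@H]1C(C)C
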